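The earlier runs and the new flask were computed with constants of no real substance, noise included.

Slowness is what the cold runs show: after 2.50 min the eta run still holds 93% of its starting material, and the zeta run 87%. You have these runs, and three new flasks to judge.

| setting | eta | delta | zeta | Saturday's | Tuesday's | Thursday's |
|---|---|---|---|---|---|---|
| starting material | 10 mM | 10 mM | 5 mM | 10 mM | 10 mM | 10 mM |
| second substrate | 10 mM | 10 mM | 10 mM | 10.0 mM | 10.0 mM | 10.0 mM |
| free catalyst | 20 µM | 31 µM | 41 µM | 41 µM | 41 µM | 41 µM |
| temperature | 85 °C | 98 °C | 85 °C | 90 °C | 105 °C |  |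
| remark | run made earlier | run made earlier | run made earlier |  |  | at 105 °C until 50 s, from then on at 90 °C |
| time |  |  |  | 2.5 min | 2.5 min | 2.5 min |

| run | time / min | target / % | starting material / % |
|---|---|---|---|
| eta | 0.167 | 0 | 101 |
| eta | 0.500 | 4 | 99 |
| eta | 0.833 | 1 | 95 |
| eta | 1.33 | 4 | 98 |
| eta | 2.00 | 5 | 94 |
| eta | 2.50 | 7 | 93 |
| delta | 0.417 | 4 | 93 |
| delta | 0.833 | 8 | 83 |
| delta | 1.33 | 17 | 75 |
| delta | 1.50 | 19 | 71 |
| delta | 2.00 | 19 | 62 |
| delta | 2.50 | 28 | 54 |
| zeta | 0.200 | 4 | 102 |
| zeta | 0.667 | 5 | 94 |
| zeta | 1.33 | 3 | 96 |
| zeta | 2.00 | 13 | 91 |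
| zeta | 2.50 | 10 | 87 |

(scatter of a reading: 2 percentage points)



* the flask with the highest amount of target, in percent of the starting material charged ("all alike" if they lie within 1.5 percentage points) (Saturday's / Tuesday's / Thursday's / all alike)
* final target, as a percentage of the starting material charged, in Saturday's
* final target, as a percentage of the starting material charged, in Tuesday's
* final target, as a percentage of the starting material charged, in Thursday's

Call A the starting material left, as a fraction of the charge, P the target on the same scale and t the time, all at a run's last reading. Then k = −ln(A)/t is a first-order loss constant, and I rescale it in proportion to catalyst to the 41 µM of the new flasks. The eta run, with the starting material of the new flasks, reads 0.0595 /min; the zeta run, with half of that starting material, reads 0.0557 /min; and the delta run reads 0.326 /min. Carrying the eta value at 85 °C and the delta value at 98 °C forward with a steady factor per degree, I get 0.815 /min at 105 °C and 0.114 /min at 90 °C.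

The large term is conversion; the correction is the gap G, the part of the charge that is neither A nor P, which reads 18.0% in the delta run, a reading with its scatter. I take the gap to grow with A times P. With P rising roughly linearly and A at its mean Ā between the charge and the last reading, this gives G = s·Ā·P·t/2. Here s is the side coefficient 0.668 /min, held fixed across temperatures. Since P and G together make up the conversion, the selectivity is φ = 1/(1 + s·Ā·t/2), and P is φ times the conversion.

Now the ladder. Tuesday's half-life is 0.851 min, so 2.94 half-lives fit into that flask. Next comes the side time, the inverse of s, 1.50 min, then the window of 2.5 min. Saturday's half-life, 6.06 min, is the longest of these, so 0.413 of one passes there, and Tuesday's is the shortest. Exposures k·t add across Thursday's change of temperature. I expect A of 75.1%, 13.1% and 41.9% for Saturday's, Tuesday's and Thursday's. Target then comes to 14.4%, 59.1% and 36.5%, with Tuesday's ahead.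

The forecast, which reads “a parallel side path with higher activation energy”, says 18%, 38% and 29% and names Tuesday's, the same flask as mine, though its figure is higher than mine for Saturday's and lower than mine for Tuesday's and Thursday's.

The flasks give 14.7% for Saturday's, 58.8% for Tuesday's and 30.9% for Thursday's, so Tuesday's holds most.

    catalyst intermediate A → free catalyst + target (k = 5.84 /s, Ea = 87.0 kJ/mol)
    catalyst intermediate B → free catalyst + second product (k = 1.44 /s, Ea = 84.0 kJ/mol)
    starting material + free catalyst ⇌ catalyst intermediate A (K = 72.3 /M, k = 9240 /M/s, Ea = 33.0 kJ/mol, ΔH = −2.00 kJ/mol)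
    2 catalyst intermediate B ⇌ resting dimer (K = 35300 /M, k = 24300 /M/s, Ea = 15.0 kJ/mol, ΔH = −33.0 kJ/mol)
    second substrate + free catalyst ⇌ catalyst intermediate B (K = 4200 /M, k = 950 /M/s, Ea = 47.0 kJ/mol, ΔH = −56.0 kJ/mol)
    starting material + target → side product (k = 0.443 /M/s, Ea = 68.0 kJ/mol)
    (constants at 90 °C)

In Thursday's, target is made 3.78 times faster than it is used up at 0.660 min, and 2.03 times faster at the end. Put Thursday's final starting material, 44.5%, into φ with the same s, and you get 34.6% of target against its 30.9%. Thursday's neighbour with 6.0 mM of second substrate ends with 22.5% of starting material, for which s gives 51.3%; that flask holds 49.7%.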